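(The runs come from a simulation for substances that don't exist; scatter was added.)

At 40.0 min the delta run has turned 43% of its starting material into product, against 34% in the zeta run, on 2.6 equiv of reagent against 1.7 equiv.

| flask | starting material | reagent | free catalyst | remark | time |
|---|---|---|---|---|---|
| zeta | 0.50 M | 1.7 equiv | 0.5 mol% | run made earlier |  |
| delta | 0.50 M | 2.6 equiv | 0.5 mol% | run made earlier |  |
| flask | 0.50 M | 1.20 equiv | 0.5 mol% |  | 50 min |

- zeta (time / min: product / %, starting material / %): 4.00: 2, 97; 10.0: 10, 90; 20.0: 21, 78; 30.0: 29, 75; 40.0: 34, 67
- delta (time / min: product / %, starting material / %): 4.00: 3, 93; 10.0: 7, 91; 20.0: 23, 76; 30.0: 36, 71; 40.0: 43, 60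

(each reading ± 2 percentage points)

- concentration of product at 50 min, in M
- concentration of starting material at 50 min, in M
- concentration of reagent at 50 min, in M

Counted as first-order in starting material, those readings give 0.0104 min⁻¹ for zeta and 0.0141 min⁻¹ for delta. Their ratio, 1.35, contains no time, and it is smaller than the reagent ratio 1.53, so the order in reagent reads 0.711. Scaled to 1.20 equiv, the zeta constant becomes 0.00811 min⁻¹, and the flask should convert a fraction 33.3% by 50 min.

The weak link is that order, which rests on one reading per run with a scatter of 2 percentage points. The starting-material column, read separately, gives a ratio of 1.28 and an order of 0.573. Its zeta constant, scaled the same way by the equivalents charged, gives the flask an apparent first-order constant 0.00820 min⁻¹, which leaves a fraction 66.4% of starting material.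

The forecast, made separately, gives 0.165 M of product (0.13 M to 0.205 M), 0.335 M of starting material (0.295 M to 0.37 M) and 0.435 M of reagent (0.395 M to 0.47 M), with the order in reagent put at about 0.6, “perhaps saturating, though noisy”.

The flask gives 0.173 M of product, 0.325 M of starting material and 0.426 M of reagent, each within the forecast's range.

    catalyst intermediate A ⇌ catalyst intermediate B (K = 0.460, k = 0.160 s⁻¹)
    starting material + free catalyst → catalyst intermediate A (k = 0.490 M⁻¹ s⁻¹)
    catalyst intermediate D → free catalyst + product (k = 2.10 s⁻¹)
    reagent + catalyst intermediate B → catalyst intermediate C (k = 0.240 M⁻¹ s⁻¹)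
    catalyst intermediate C ⇌ by-product + catalyst intermediate D (K = 0.320 M, k = 0.190 s⁻¹)

The fraction 64.9% of starting material left in the flask corresponds to an apparent first-order constant of 0.00864 min⁻¹, against 0.00820 min⁻¹ reckoned beforehand. The neighbouring flask carries 0.3 mol% of free catalyst instead of 0.5 mol%, with the other charges and the time held. With the constant taken as proportional to the loading, the flask's 0.00864 min⁻¹ scales to 0.00518 min⁻¹, and the same exponential leaves a fraction 77.2% at 50 min. That neighbouring flask holds 0.109 M of product, and 78% of its starting material remains.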